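(The readings are calculated on assumed constants; noise was put on by code.)

The balance of substrate, the limiting reagent, is the invariant here: what leaves it is held as target or as side product, so once substrate reads zero, the side product is the remainder of the target fraction y.

| flask | substrate | gas phase | remark | time |
|---|---|---|---|---|
| oak | 13 mM | 8.9 mM (held) | run made earlier |  |
| maple | 30 mM | 8.9 mM (held) | run made earlier |  |
| flask | 20 mM | 8.9 mM (held) |  | 15 min |

| run | time / min | target / % | substrate / % |
|---|---|---|---|
| oak | 1.00 | 64.9 | 11.5 |
| oak | 3.00 | 70.9 | 0 |
| oak | 6.00 | 71.0 | 0 |
| oak | 10.0 | 70.9 | 0 |
| maple | 0.667 | 45.9 | 20.2 |
| maple | 1.50 | 52.0 | 2.0 |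
| maple | 4.00 | 52.8 | 0 |
| maple | 10.0 | 52.7 | 0 |

(standard deviation of a reading: 0.3 percentage points)

- percentages count the substrate that a species holds: one side product counts as two
- target is meant together with its crystals
- solid, in amounts per volume of the solution: crystals
- at the start none of the gas is dissolved
- what was read earlier has a scatter of 0.3 percentage points, one standard deviation
- on the list of suspects stand: crystals <-> target; substrate + target -> side product; gas phase <-> dissolved gas; substrate + dissolved gas -> target
- the reaction counts as stopped when no species that holds the substrate changes by six tenths of a point or more over the second half of the time

- the state of affairs at 15 min: stopped, and by what, or still going (forward and back rates have come level / it is still moving / all of the substrate has reacted)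
- amount of target at 15 min, in percent of the substrate charged

Time adds target while substrate stands, and in the oak run substrate reads 0 % at 3.00 min, after which target stays near 70.9 % up to 10.0 min, and the 15 min of this flask is longer than that first stretch of the oak run. The gas phase feeds the wanted step but is held at 8.9 mM in oak, maple and this flask alike, so it enters as a constant. The charge of substrate does turn the outcome, since more charge puts more target in substrate's way: target falls from 70.9 % at 13 mM to 52.7 % at 30 mM.

With dissolved gas taken as steady, and mean target taken as the midpoint between nothing and its final value, the balance gives a selectivity rule of the reckoning here: the target level at which both routes use substrate equally, as a fraction of the charge, is y times one plus y, divided by 2 and by the remainder. Rescaled to this flask's charge, oak gives 1.35 and maple 1.28, and their mean, 1.31, is the crossover fraction. Solved for y, it gives 61.9 %. That crossover is 26.3 mM, whereas the forecast integrates to 29 mM and says 62 %, and that all of the substrate has reacted: “the plateaus are flat, so nothing reverses”.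

This flask gives 61.9 % of target at 15 min, by which time all of the substrate has reacted, with 0 % of the charge left as substrate, and crystals stand at 0 % there.

    crystals ⇌ target, rate k1*(cs1 - [target]) while solid is left; crystals form when [target] > cs1 (solubility = 19.0 mM, k = 0.383 /s)
    substrate + target → side product (k = 1.05 /M/s)
    gas phase ⇌ dissolved gas, rate k3*(csat - [dissolved gas]) (kL = 9.74 /s)
    substrate + dissolved gas → target (k = 3.40 /M/s)

On the neighbour charged with 80 mM of substrate, the same crossover level is a fraction 0.329 of the charge, which gives 33.1 %, and that neighbour holds 32.4 % of its charge as target at 15.0 min, crystals included, which stand at 8.67 % of that charge.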